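**Retrosynthetic overview**
1. Cut C14–C15' of the central (E)-2-alkylenal. C14, the normally nucleophilic α-carbon of the trans-fused C20 aldehyde, is made electrophilic as its enamine radical cation (a one-electron enolonium equivalent). It is joined to the nucleophilic alkenyl–boron carbon C15' of the cis-fused C20 half, and the new alkene is then moved into conjugation.
2. Each C20 half comes from a C9 enolate of an 8-oxodecalin and one shared (S)-iodide (C11–C16, silyl-alkyne terminus). C8=CH2 is made by methylenation. The alkyne becomes either CHO or CH=CH–BF3K.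
3. The cis-decalin enolate comes from Me2CuLi and the 5β-H octalone. The trans-decalin enolate comes from Li/NH3 opening of a 9β,10β-cyclopropyl ketone made from the 5α-H octalone.
4. Both octalones come from one (S)-tetralin acid by Birch reduction, as a C5-epimer pair in which both epimers are used. C4 is set by asymmetric hydrovinylation of the methylidene tetralin from 6-methoxy-1-tetralone.
5. Ring order: no carbocycle is built. Ring A and ring B arrive with the tetralone, ring B is dearomatised, and only a transient cyclopropane is made and reopened.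

Assumption: the SMILES is taken literally, so the aldehyde-bearing (unprimed) half is a normal trans-fused labdane (4S,5R,9S,10R,13S) and the primed half is its C5' epimer (cis-fused, 5'S); labdane numbering is used, β is the face of C20 and C19, and where the sense of induction of a chiral ligand is not known for the exact substrate the antipode named is the one expected by analogy (the other is equally available).

**Route**

Step 1
Reactants: 1 6-methoxy-1-tetralone
Product: 2 6-methoxy-1-methylidene-1,2,3,4-tetrahydronaphthalene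
Conditions: Ph3PCH3Br, KOt-Bu, THF, 0 °C → rt
Reagents that add atoms: methyltriphenylphosphonium bromide C[P+](c1ccccc1)(c1ccccc1)c1ccccc1.[Br-]
Why: Wittig methylenation of an unhindered aryl ketone, in which the new carbon later becomes the C18/C18' methyl group and no stereocentre is formed.

Step 2
Reactants: 2 6-methoxy-1-methylidene-1,2,3,4-tetrahydronaphthalene
Product: 3 (1R)-1-ethenyl-6-methoxy-1-methyl-1,2,3,4-tetrahydronaphthalene
Conditions: C2H4 (1 atm), [Ni(C3H5)Br]2 (1 mol %), (Ra,Sc,Sc)-BINOL bis(1-phenylethyl)amine phosphoramidite (2 mol %), Na[B(3,5-(CF3)2C6H3)4] (2 mol %), CH2Cl2, −55 °C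
Reagents that add atoms: ethylene C=C
Why: Nickel-hydride asymmetric hydrovinylation: Ni–H adds to the 1,1-disubstituted styrene to give the tertiary benzylic nickel alkyl, ethylene inserts and β-hydride elimination releases the vinyl group, and the phosphoramidite selects the face so that the quaternary carbon C4/C4' shared by both halves is set here.

Step 3
Reactants: 3 (1R)-1-ethenyl-6-methoxy-1-methyl-1,2,3,4-tetrahydronaphthalene
Product: 4 (1S)-6-methoxy-1-methyl-1,2,3,4-tetrahydronaphthalene-1-carboxylic acid
Conditions: KMnO4 (10 mol %), NaIO4 (6 equiv), t-BuOH/H2O, phosphate buffer pH 7–8, rt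
Reagents that add atoms: sodium periodate [Na+].[O-]I(=O)(=O)=O; potassium permanganate [K+].[O-][Mn](=O)(=O)=O
Why: Lemieux–von Rudloff cleavage takes the only alkene to the acid in one pot, the anisole ring survives the buffered catalytic permanganate, and the quaternary centre is untouched (the descriptor changes from R to S by priority only).

Step 4
Reactants: 4 (1S)-6-methoxy-1-methyl-1,2,3,4-tetrahydronaphthalene-1-carboxylic acid
Product: 5 (1S)-6-methoxy-1-methyl-1,2,3,4,5,8-hexahydronaphthalene-1-carboxylic acid
Conditions: Li, NH3(l), THF, t-BuOH, −78 → −33 °C; cold aqueous NaH2PO4 to pH 5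
Reagents that add atoms: none
Why: Birch reduction of the anisole ring (ring B) gives the 2,5-dihydroanisole with the methoxy- and alkyl-bearing carbons left on the double bonds, while the carboxylate is inert to the dissolving metal.

Step 5
Reactants: 5 (1S)-6-methoxy-1-methyl-1,2,3,4,5,8-hexahydronaphthalene-1-carboxylic acid
Product: 7 2-(trimethylsilyl)ethyl (1S,8aS)-1-methyl-6-oxo-1,2,3,4,6,7,8,8a-octahydronaphthalene-1-carboxylate (5β-H octalone; H5 cis to the ester) + 8 its (1S,8aR) epimer (5α-H octalone; H5 trans to the ester), via enol-ether ester 6 (not isolated)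
Conditions: Me3SiCH2CH2OH, PPh3, DIAD, THF, 0 °C → rt; then 2 M HCl, THF, 40 °C; chromatography
Reagents that add atoms: 2-(trimethylsilyl)ethanol C[Si](C)(C)CCO; water O
Why: Mitsunobu esterification (the hindered carboxylate attacks a primary alkoxyphosphonium carbon) followed by enol-ether hydrolysis and acid conjugation creates C5 under thermodynamic control as a roughly 1:1 pair, because the epimers differ only in whether CH3 or CO2R is axial on C4; both are used (7 for the cis half, 8 for the trans half) and either can be re-equilibrated with acid.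

Step 6
Reactants: 9 (E)-but-2-enal; 10 ethynyltri(propan-2-yl)silane
Product: 11 (3S)-3-methyl-5-[tri(propan-2-yl)silyl]pent-4-ynal
Conditions: [Rh(OAc)(C2H4)2]2 (2.5 mol %), (R)-DTBM-SEGPHOS (6 mol %), MeOH, 40 °C
Reagents that add atoms: none
Why: Rhodium-catalysed asymmetric conjugate alkynylation of an enal, in which the bulky silyl group suppresses alkyne dimerisation and the bisphosphine sets the methyl-bearing centre that becomes both C13 and C13' (S).

Step 7
Reactants: 11 (3S)-3-methyl-5-[tri(propan-2-yl)silyl]pent-4-ynal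
Product: 12 (3S)-3-methyl-5-[tri(propan-2-yl)silyl]pent-4-yn-1-ol
Conditions: NaBH4, MeOH, 0 °C
Reagents that add atoms: none
Why: Borohydride reduction of an aldehyde, with the β-stereocentre not enolisable under these conditions.

Step 8
Reactants: 12 (3S)-3-methyl-5-[tri(propan-2-yl)silyl]pent-4-yn-1-ol
Product: 13 [(3S)-5-iodo-3-methylpent-1-yn-1-yl]tri(propan-2-yl)silane
Conditions: I2, PPh3, imidazole, CH2Cl2, 0 °C → rt
Reagents that add atoms: iodine [I][I]
Why: Appel-type (Garegg–Samuelsson) iodination of a primary alcohol by SN2 at the CH2 group, two carbons away from the stereocentre.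

Step 9
Reactants: 7 5β-H octalone ester; 13 (S)-iodide
Product: 15 2-(trimethylsilyl)ethyl 8-oxo-15-[tri(propan-2-yl)silyl]-17-nor-5β-labd-14-yn-19-oate (cis-decalin; 5β-H; 10β-CH3; 9α-H; 13S), via lithium enolate 14 (not isolated)
Conditions: Me2CuLi (1.2 equiv), Et2O, −20 → 0 °C; then 13 (1.5 equiv), THF/HMPA, −40 → 0 °C, cold quench
Reagents that add atoms: lithium dimethylcuprate [Li+].C[Cu-]C
Why: Gilman conjugate addition with enolate alkylation: the cuprate attacks C10' on the face syn to H5' (the usual cis selectivity of octalones, reinforced because the other face is blocked by the axial 4α-methyl), and the regiodefined C9' enolate is alkylated kinetically from the same open β face (the α face is shielded by C1' or C4' in either cis-decalin conformer), which sets 10'β-CH3 and 9'α-H.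

Step 10
Reactants: 15 cis-decalin ketone
Product: 16 2-(trimethylsilyl)ethyl 15-[tri(propan-2-yl)silyl]-5β-labd-8(17)-en-14-yn-19-oate
Conditions: Zn, CH2Br2, TiCl4 (pre-aged reagent), CH2Cl2, 0 °C → rt
Reagents that add atoms: dibromomethane C(Br)Br
Why: Takai–Lombardo methylenation is non-basic, so the kinetically set and epimerisable C9' is not scrambled, and the hindered ester and the silyl alkyne are inert.

Step 11
Reactants: 16 cis-series silyl alkyne ester
Product: 17 (13S)-5β-labd-8(17)-en-14-yn-19-oic acid
Conditions: Bu4NF (3 equiv), THF, rt; 1 M HCl work-up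
Reagents that add atoms: none
Why: One fluoride treatment does two jobs, C-desilylation of the alkyne and β-silyl fragmentation of the silylethyl ester, and the latter occurs at silicon so the steric hindrance of the C19' carbonyl does not matter.

Step 12
Reactants: 17 (13S)-5β-labd-8(17)-en-14-yn-19-oic acid
Product: 19 potassium [(14E)-19-hydroxy-19-oxo-5β-labda-8(17),14-dien-15-yl]trifluoroborate, via alkenyl pinacolboronate 18 (not isolated)
Conditions: KOt-Bu (1.1 equiv), CuCl (5 mol %), Xantphos (5 mol %), B2pin2 (1.1 equiv), MeOH (2 equiv), THF, rt; then aqueous KHF2, MeOH, rt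
Reagents that add atoms: bis(pinacolato)diboron CC1(C)OB(OC1(C)C)B1OC(C)(C)C(C)(C)O1; potassium hydrogen difluoride [K+].F.[F-]
Why: Copper-catalysed syn borylcupration–protonation (formal hydroboration) of the terminal alkyne places boron on C15' with E geometry, leaves the unactivated 1,1-disubstituted alkene and the carboxylate alone, and KHF2 then gives the crystalline trifluoroborate.

Step 13
Reactants: 8 5α-H octalone ester
Product: 20 2-(trimethylsilyl)ethyl (1S,6S,8aR)-6-hydroxy-1-methyl-1,2,3,4,6,7,8,8a-octahydronaphthalene-1-carboxylate (8β-OH allylic alcohol)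
Conditions: LiBH(s-Bu)3, THF, −78 °C; then H2O
Reagents that add atoms: none
Why: 1,2-reduction of a β,β-disubstituted enone by a bulky borohydride proceeds by equatorial attack from the α face and gives the pseudo-axial 8β-alcohol, the epimer needed to direct the next step to the β face.

Step 14
Reactants: 20 8β-OH allylic alcohol
Product: 21 cyclopropyl carbinol (20 with a CH2 bridge across C9–C10 on the β face, cis to 8-OH and to the ester)
Conditions: Et2Zn (3 equiv), CH2I2 (3 equiv), CH2Cl2, −10 °C → rt
Reagents that add atoms: diiodomethane C(I)I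
Why: Hydroxyl-directed Simmons–Smith (Furukawa) cyclopropanation delivers the methylene from the face of the zinc alkoxide, which overrides the steric bias of the axial ester and places the future C20 carbon β on C10, trans to 5α-H.

Step 15
Reactants: 21 cyclopropyl carbinol
Product: 22 9β,10β-cyclopropyl ketone
Conditions: Dess–Martin periodinane, CH2Cl2, rt
Reagents that add atoms: none
Why: Dess–Martin oxidation of a secondary alcohol under neutral conditions leaves the cyclopropane and the ester untouched.

Step 16
Reactants: 22 9β,10β-cyclopropyl ketone; 13 (S)-iodide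
Product: 25 2-(trimethylsilyl)ethyl 8-oxo-15-[tri(propan-2-yl)silyl]-17-norlabd-14-yn-19-oate (trans-decalin; 5α-H; 10β-CH3; 9α-H; 13S), via lithium enolate 23 (not isolated), via 9-epi ketone 24 (not isolated)
Conditions: Li (2.05 equiv), NH3(l)/THF, −78 °C; then 13 (2 equiv), −78 → −33 °C; crude product NaOMe (0.2 equiv), MeOH, rt
Reagents that add atoms: none
Why: Dissolving-metal cleavage of a cyclopropyl ketone breaks the outer C9–CH2 bond (best overlap with the carbonyl π system, and a primary rather than tertiary carbanion), which leaves the 10β-methyl group and a regiospecific C9 enolate; reductive alkylation occurs axially anti to that methyl, and base equilibration then moves the side chain into the equatorial 9β position (9α-H) of the rigid trans-decalin.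

Step 17
Reactants: 25 trans-decalin ketone
Product: 26 2-(trimethylsilyl)ethyl 15-[tri(propan-2-yl)silyl]labd-8(17)-en-14-yn-19-oate
Conditions: Ph3PCH3Br, KOt-Bu, THF, 0 °C → reflux
Reagents that add atoms: methyltriphenylphosphonium bromide C[P+](c1ccccc1)(c1ccccc1)c1ccccc1.[Br-]
Why: Wittig methylenation of the 8-ketone, in which C9 already has its thermodynamic configuration so the basic ylide cannot erode it.

Step 18
Reactants: 26 trans-series silyl alkyne ester
Product: 27 (13S)-labd-8(17)-en-14-yn-19-oic acid
Conditions: Bu4NF (3 equiv), THF, rt; 1 M HCl work-up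
Reagents that add atoms: none
Why: The same fluoride-induced double desilylation as in step 11 (alkyne C–Si cleavage and silylethyl ester fragmentation).

Step 19
Reactants: 27 (13S)-labd-8(17)-en-14-yn-19-oic acid
Product: 28 (13S)-15-oxolabd-8(17)-en-19-oic acid
Conditions: [CpRu(MeCN)3]PF6 (5 mol %), 2-diphenylphosphino-6-(2,4,6-triisopropylphenyl)pyridine (10 mol %), acetone/H2O 4:1, 55 °C
Reagents that add atoms: water O
Why: Ruthenium-catalysed anti-Markovnikov alkyne hydration through a vinylidene complex gives the aldehyde directly, is specific for terminal alkynes, and tolerates the free acid and the exocyclic alkene.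

Step 20
Reactants: 28 (13S)-15-oxolabd-8(17)-en-19-oic acid; 19 cis-series potassium alkenyltrifluoroborate
Product: 30 CNP0229303.1, via skipped enal 29 (not isolated)
Conditions: (2S,5S)-5-benzyl-2-tert-butyl-3-methylimidazolidin-4-one·CF3CO2H (20 mol %), (NH4)2Ce(NO3)6 (2.5 equiv), NaHCO3, H2O, DME, −50 °C, dark, 19 (1.5 equiv); extractive work-up; then DBU (3 equiv), CH2Cl2, rt; 1 M HCl wash
Reagents that add atoms: none
Why: Proposed new method: the enamine of 28 is oxidised by the ceric salt to a three-π-electron radical cation in which C14, normally the nucleophilic α-carbon, is electrophilic (an enolonium equivalent); it is trapped at the boron-bearing carbon C15' of the π-nucleophilic borate, a second oxidation gives a β-borato cation that loses BF3 to give the E-alkene, and iminium hydrolysis gives 29; DBU then moves the double bond into conjugation through the C15–C14–C15'–C14' dienolate to the thermodynamic (E)-enal, which erases C14 and cannot touch C13 or C13' because neither belongs to that dienolate; the closest known reaction type is the organo-SOMO α-vinylation of aldehydes with potassium alkenyltrifluoroborates, and what is new is the alkyl-substituted borate, the two unprotected C20 acids and the telescoped conjugation.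

**Compound list**
1 | 6-methoxy-1-tetralone | COc1ccc2c(c1)CCCC2=O | starting material
2 | 6-methoxy-1-methylidene-1,2,3,4-tetrahydronaphthalene | COc1ccc2c(c1)CCCC2=C | intermediate
3 | (1R)-1-ethenyl-6-methoxy-1-methyl-1,2,3,4-tetrahydronaphthalene | COc1ccc2c(c1)CCC[C@]2(C)C=C | intermediate
4 | (1S)-6-methoxy-1-methyl-1,2,3,4-tetrahydronaphthalene-1-carboxylic acid | COc1ccc2c(c1)CCC[C@]2(C)C(=O)O | intermediate
5 | (1S)-6-methoxy-1-methyl-1,2,3,4,5,8-hexahydronaphthalene-1-carboxylic acid | COC1=CCC2=C(C1)CCC[C@]2(C)C(=O)O | intermediate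
6 | 2-(trimethylsilyl)ethyl ester of 5 (not isolated) | COC1=CCC2=C(C1)CCC[C@]2(C)C(=O)OCC[Si](C)(C)C | intermediate
7 | 2-(trimethylsilyl)ethyl (1S,8aS)-1-methyl-6-oxo-1,2,3,4,6,7,8,8a-octahydronaphthalene-1-carboxylate (5β-H) | O=C1CC[C@H]2C(CCC[C@]2(C)C(=O)OCC[Si](C)(C)C)=C1 | intermediate
8 | 2-(trimethylsilyl)ethyl (1S,8aR)-1-methyl-6-oxo-1,2,3,4,6,7,8,8a-octahydronaphthalene-1-carboxylate (5α-H) | O=C1CC[C@@H]2C(CCC[C@]2(C)C(=O)OCC[Si](C)(C)C)=C1 | intermediate
9 | (E)-but-2-enal | C/C=C/C=O | starting material
10 | ethynyltri(propan-2-yl)silane | C#C[Si](C(C)C)(C(C)C)C(C)C | starting material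
11 | (3S)-3-methyl-5-[tri(propan-2-yl)silyl]pent-4-ynal | O=CC[C@H](C)C#C[Si](C(C)C)(C(C)C)C(C)C | intermediate
12 | (3S)-3-methyl-5-[tri(propan-2-yl)silyl]pent-4-yn-1-ol | OCC[C@H](C)C#C[Si](C(C)C)(C(C)C)C(C)C | intermediate
13 | [(3S)-5-iodo-3-methylpent-1-yn-1-yl]tri(propan-2-yl)silane | ICC[C@H](C)C#C[Si](C(C)C)(C(C)C)C(C)C | intermediate
14 | lithium C8'–C9' enolate of the 10β-methyl cis-decalone ester (not isolated) | [Li+].C1=C([O-])CC[C@H]2[C@]1(C)CCC[C@]2(C)C(=O)OCC[Si](C)(C)C | intermediate
15 | 2-(trimethylsilyl)ethyl 8-oxo-15-[tri(propan-2-yl)silyl]-17-nor-5β-labd-14-yn-19-oate (9α-H, 13S) | CC(C)[Si](C#C[C@@H](C)CC[C@H]1C(=O)CC[C@H]2[C@]1(C)CCC[C@]2(C)C(=O)OCC[Si](C)(C)C)(C(C)C)C(C)C | intermediate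
16 | 2-(trimethylsilyl)ethyl 15-[tri(propan-2-yl)silyl]-5β-labd-8(17)-en-14-yn-19-oate | CC(C)[Si](C#C[C@@H](C)CC[C@H]1C(=C)CC[C@H]2[C@]1(C)CCC[C@]2(C)C(=O)OCC[Si](C)(C)C)(C(C)C)C(C)C | intermediate
17 | (13S)-5β-labd-8(17)-en-14-yn-19-oic acid | C#C[C@@H](C)CC[C@H]1C(=C)CC[C@H]2[C@]1(C)CCC[C@]2(C)C(=O)O | intermediate
18 | potassium (14E)-15-(4,4,5,5-tetramethyl-1,3,2-dioxaborolan-2-yl)-5β-labda-8(17),14-dien-19-oate (not isolated) | CC1(C)OB(/C=C/[C@@H](C)CC[C@H]2C(=C)CC[C@H]3[C@]2(C)CCC[C@]3(C)C(=O)[O-])OC1(C)C.[K+] | intermediate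
19 | potassium [(14E)-19-hydroxy-19-oxo-5β-labda-8(17),14-dien-15-yl]trifluoroborate | [K+].F[B-](F)(F)/C=C/[C@@H](C)CC[C@H]1C(=C)CC[C@H]2[C@]1(C)CCC[C@]2(C)C(=O)O | intermediate
20 | 2-(trimethylsilyl)ethyl (1S,6S,8aR)-6-hydroxy-1-methyl-1,2,3,4,6,7,8,8a-octahydronaphthalene-1-carboxylate (8β-OH) | O[C@H]1CC[C@@H]2C(CCC[C@]2(C)C(=O)OCC[Si](C)(C)C)=C1 | intermediate
21 | 8β-hydroxy-9β,10β-methano decalin ester (cyclopropyl carbinol) | O[C@H]1CC[C@@H]2[C@@]3(CCC[C@]2(C)C(=O)OCC[Si](C)(C)C)C[C@@H]13 | intermediate
22 | 8-oxo-9β,10β-methano decalin ester (cyclopropyl ketone) | O=C1CC[C@@H]2[C@@]3(CCC[C@]2(C)C(=O)OCC[Si](C)(C)C)C[C@@H]13 | intermediate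
23 | lithium C8–C9 enolate of the 10β-methyl trans-decalone ester (not isolated) | [Li+].[O-]C1CC[C@@H]2[C@](C)(CCC[C@]2(C)C(=O)OCC[Si](C)(C)C)C=1 | intermediate
24 | 9-epimer of 25 (9β-H, axial side chain; not isolated) | O=C1CC[C@@H]2[C@](C)(CCC[C@]2(C)C(=O)OCC[Si](C)(C)C)[C@@H]1CC[C@H](C)C#C[Si](C(C)C)(C(C)C)C(C)C | intermediate
25 | 2-(trimethylsilyl)ethyl 8-oxo-15-[tri(propan-2-yl)silyl]-17-norlabd-14-yn-19-oate (5α-H, 9α-H, 13S) | O=C1CC[C@@H]2[C@](C)(CCC[C@]2(C)C(=O)OCC[Si](C)(C)C)[C@H]1CC[C@H](C)C#C[Si](C(C)C)(C(C)C)C(C)C | intermediate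
26 | 2-(trimethylsilyl)ethyl 15-[tri(propan-2-yl)silyl]labd-8(17)-en-14-yn-19-oate | C=C1CC[C@@H]2[C@](C)(CCC[C@]2(C)C(=O)OCC[Si](C)(C)C)[C@H]1CC[C@H](C)C#C[Si](C(C)C)(C(C)C)C(C)C | intermediate
27 | (13S)-labd-8(17)-en-14-yn-19-oic acid | C=C1CC[C@@H]2[C@](C)(CCC[C@]2(C)C(=O)O)[C@H]1CC[C@H](C)C#C | intermediate
28 | (13S)-15-oxolabd-8(17)-en-19-oic acid | C=C1CC[C@@H]2[C@](C)(CCC[C@]2(C)C(=O)O)[C@H]1CC[C@H](C)CC=O | intermediate
29 | β,γ-unsaturated (skipped) enal with a C14–C15' single bond and a 15'E alkene; C14 epimers not assigned (not isolated) | C=C1CC[C@@H]2[C@](C)(CCC[C@]2(C)C(=O)O)[C@H]1CC[C@H](C)C(C=O)/C=C/[C@@H](C)CC[C@H]1C(=C)CC[C@H]2[C@]1(C)CCC[C@]2(C)C(=O)O | intermediate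
30 | CNP0229303.1: (14E)-enal joining C14 of the trans-fused half (4S,5R,9S,10R,13S) to C15' of the cis-fused half (4'S,5'S,9'S,10'R,13'S); 19,19'-dioic acid | C=C1CC[C@@H]2[C@](C)(CCC[C@]2(C)C(=O)O)[C@H]1CC[C@H](C)/C(C=O)=C\C[C@@H](C)CC[C@H]1C(=C)CC[C@H]2[C@]1(C)CCC[C@]2(C)C(=O)O | target

**Step count**
- Total: 20 steps.
- Longest linear sequence: 13 steps (steps 1–5, then 13–20).

**The three steps most likely to fail**

**Step 20.** An alkyl-substituted borate may trap the radical cation too slowly, or the ceric salt may be tied up by the two free carboxylates. The fallback is a closed-shell enolonium route that sets out from 28 and 19 and comes back at 29. 28 is persilylated with Me3SiOTf/Et3N to trimethylsilyl 15-(trimethylsilyloxy)labda-8(17),14-dien-19-oate F1. F1 is oxidised at −78 °C with PhI(OAc)2/BF3·OEt2 to the iodine-bound enolonium ion. 19, which BF3·OEt2 converts into the alkenyldifluoroborane, is then added as the carbon nucleophile. Aqueous work-up removes the silyl ester and gives 29, which DBU carries on to 30 as before.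

**Step 9.** The hindered copper-containing enolate next to the new quaternary carbon may exchange protons faster than it attacks an unactivated primary iodide. The fallback reverses the polarity of the C9'–C11' bond, sets out from 7 and 13, and comes back at 15. Me2CuLi/Me3SiCl converts 7 into the 8-trimethylsilyl enol ether of the 10β-methyl cis-decalone ester F2. 13 is treated with t-BuLi and then ZnBr2 (0.5 equiv) to give bis{(3S)-3-methyl-5-[tri(propan-2-yl)silyl]pent-4-yn-1-yl}zinc F3. F2 is cleaved with MeLi to copper-free 14, oxidised with PhI(OH)OTs to its enolonium species and alkylated by F3. The zinc reagent has to enter from the same open β face, so 15 is obtained with the same C9' configuration.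

**Step 16.** The alkylation in ammonia may be slow, and the ester may be attacked by the metal. The fallback uses a carbonyl electrophile instead of the iodide, sets out from 22 and 11, and comes back at 25. After the Li/NH3 opening the enolate is trapped with Me3SiCl/Et3N as the 8-trimethylsilyl enol ether of the 10β-methyl trans-decalone ester F4. A TiCl4-mediated Mukaiyama aldol addition to 11 gives the 11-hydroxy ketone F5. Catalytic TsOH in hot benzene dehydrates F5 to the 9(11)-en-8-one F6. Conjugate reduction with [(Ph3P)CuH]6 followed by NaOMe/MeOH equilibration gives the equatorial 9α-H ketone 25. This works in the trans series because C9 is the thermodynamic centre there.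

**Further compounds**
F1 | step 20 | trimethylsilyl 15-(trimethylsilyloxy)labda-8(17),14-dien-19-oate (enol ether E/Z mixture) | C=C1CC[C@@H]2[C@](C)(CCC[C@]2(C)C(=O)O[Si](C)(C)C)[C@H]1CC[C@H](C)C=CO[Si](C)(C)C
F2 | step 9 | 8-trimethylsilyl enol ether of the 10β-methyl cis-decalone ester | C1=C(O[Si](C)(C)C)CC[C@H]2[C@]1(C)CCC[C@]2(C)C(=O)OCC[Si](C)(C)C
F3 | step 9 | bis{(3S)-3-methyl-5-[tri(propan-2-yl)silyl]pent-4-yn-1-yl}zinc | [Zn](CC[C@H](C)C#C[Si](C(C)C)(C(C)C)C(C)C)CC[C@H](C)C#C[Si](C(C)C)(C(C)C)C(C)C
F4 | step 16 | 8-trimethylsilyl enol ether of the 10β-methyl trans-decalone ester | C[Si](C)(C)OC1CC[C@@H]2[C@](C)(CCC[C@]2(C)C(=O)OCC[Si](C)(C)C)C=1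
F5 | step 16 | 11-hydroxy derivative of 25 (C9 and C11 epimers) | O=C1CC[C@@H]2[C@](C)(CCC[C@]2(C)C(=O)OCC[Si](C)(C)C)C1C(O)C[C@H](C)C#C[Si](C(C)C)(C(C)C)C(C)C
F6 | step 16 | 9(11)-dehydro derivative of 25 (exocyclic enone) | O=C1CC[C@@H]2[C@](C)(CCC[C@]2(C)C(=O)OCC[Si](C)(C)C)C1=CC[C@H](C)C#C[Si](C(C)C)(C(C)C)C(C)C
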